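**Retrosynthetic overview**

1. Locants of the fused system: peroxide O1–O2, C3 (quaternary; methyl and 10-phenyldecyl), C4 (CH2), C4a (quaternary; methyl and lactone O5), C6 (C=O), C7 (CH2), C7a (CH–O1). The 1,2-dioxane is cut last and at both C–O bonds: O2–C3 and O1–C7a lead back to O2 gas, a 1,1-disubstituted alkene (C3=CH2) and a butenolide (C7=C7a).
2. Enabling feature: the peroxide bridges a fully substituted, methyl-bearing carbon (C3, a tertiary radical site once a hydrogen atom is added to =CH2) and the β-carbon of the γ-lactone (C7a, a Michael acceptor). C3 and C7a are 1,4-related through C4 and the quaternary C4a, so a peroxide on C3 is placed for 6-exo closure and C4a dictates the cis fusion.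
3. Butenolide (lactone ring) ⇐ Z-selective olefination and lactonisation of a tertiary α-hydroxy aldehyde ⇐ primary/tertiary 1,2-diol.
4. Diol ⇐ copper-catalysed opening of an enantiopure 2-methyl epoxy alcohol (source of C4a) by a 1-alkylvinyl Grignard reagent, itself made from three commercial pieces by two Grignard couplings.
5. Order of ring formation: phenyl ring bought; γ-lactone in step 5; 1,2-dioxane in step 6.

Key step: step 6

Assumption: (R)-2-methylglycidol 1 is bought as the single enantiomer. C3 of the target arises in step 6 without substrate control, so the target is the (3R) epimer separated after that step.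

**Route**

Step 1
Reactants: 2 phenylmagnesium bromide; 3 1,9-dibromononane
Product: 4 (9-bromononyl)benzene
Conditions: Li2CuCl4 (3 mol %), 3 (3 equiv), THF, 0 °C → rt
Reagents that add atoms: none
Why: Kochi-type copper-catalysed coupling of a Grignard reagent with a primary alkyl bromide, in which the excess of 3 should hold double arylation down; no stereocentre is formed.

Step 2
Reactants: 4 (9-bromononyl)benzene; 5 2,3-dibromoprop-1-ene
Product: 7 2-bromo-12-phenyldodec-1-ene, via alkyl Grignard reagent 6 (not isolated)
Conditions: Mg, THF, 40 °C; then 5, CuI (5 mol %), 0 °C → rt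
Reagents that add atoms: none
Why: Allylic substitution of the primary C–Br bond of 5 by the alkyl Grignard reagent (SN2 and SN2′ give the same product) should leave the vinylic bromide untouched; no stereocentre is formed.

Step 3
Reactants: 7 2-bromo-12-phenyldodec-1-ene; 1 (R)-2-methylglycidol
Product: 10 (2S)-2-methyl-4-methylidene-14-phenyltetradecane-1,2-diol, via alkenyl Grignard reagent 8 (not isolated), via lithium alkoxide 9 (not isolated)
Conditions: 7: Mg, THF, 50 °C; 1: n-BuLi, THF, −78 °C; combine, CuI (10 mol %), −30 → 0 °C; H2O
Reagents that add atoms: none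
Why: Copper-catalysed SN2 opening of the 2,2-disubstituted epoxide at its unhindered CH2 terminus by the alkenyl Grignard reagent does not touch the quaternary centre, so the configuration of 1 is carried into 10 (the descriptor changes from R to S only because the CIP ranks of the two CH2 groups swap), and prior O-lithiation saves one equivalent of 8.

Step 4
Reactants: 10 (2S)-2-methyl-4-methylidene-14-phenyltetradecane-1,2-diol
Product: 11 (2S)-2-hydroxy-2-methyl-4-methylidene-14-phenyltetradecanal
Conditions: IBX (2-iodoxybenzoic acid), EtOAc, 75 °C
Reagents that add atoms: none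
Why: IBX oxidation of the primary alcohol of a 1,2-diol should stop at the aldehyde without C–C cleavage and cannot touch the tertiary alcohol or the alkene; the stereocentre has no α-hydrogen and cannot epimerise.

Step 5
Reactants: 11 (2S)-2-hydroxy-2-methyl-4-methylidene-14-phenyltetradecanal; 12 methyl 2-[bis(2,2,2-trifluoroethoxy)phosphoryl]acetate
Product: 14 (5S)-5-methyl-5-(2-methylidene-12-phenyldodecyl)furan-2(5H)-one, via Z-hydroxy enoate 13 (not isolated)
Conditions: 12, KN(SiMe3)2, 18-crown-6, THF, −78 °C; then 11, −78 → 0 °C; then TsOH (cat.), CH2Cl2, rt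
Reagents that add atoms: none
Why: Still–Gennari Z-selective Horner–Wadsworth–Emmons olefination of an α-oxygenated aldehyde followed by acid-catalysed lactonisation of the cis γ-hydroxy enoate closes the lactone ring; no new stereocentre is formed and C5 of the butenolide keeps the configuration of 1.

Step 6
Reactants: 14 (5S)-5-methyl-5-(2-methylidene-12-phenyldodecyl)furan-2(5H)-one
Product: 17 (3R,4aS,7aS)-3,4a-dimethyl-3-(10-phenyldecyl)tetrahydro-3H-furo[3,2-c][1,2]dioxin-6(4H)-one, via silyl peroxide 15 (not isolated), via hydroperoxide 16 (not isolated)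
Conditions: Co(thd)2 (thd = 2,2,6,6-tetramethylheptane-3,5-dionate; 10 mol %), Et3SiH, O2 (1 atm), ClCH2CH2Cl, rt; short SiO2 plug; then HCl (cat.), MeOH, 0 °C; then Et2NH, CF3CH2OH, rt
Reagents that add atoms: dioxygen, O=O
Why: The cobalt hydride formed from Co(thd)2, O2 and Et3SiH should transfer a hydrogen atom to the =CH2 terminus of the electron-rich 1,1-disubstituted alkene (Markovnikov), the tertiary radical at the carbon that becomes C3 captures O2, and the cobalt peroxide is silylated to 15; methanolysis frees hydroperoxide 16, whose peroxide anion (Et2NH in CF3CH2OH) adds to the butenolide β-carbon. The closest known reaction types are the Mukaiyama–Isayama hydroperoxysilylation of 1,1-disubstituted alkenes and the amine-promoted intramolecular oxa-Michael addition of hydroperoxides to unsaturated lactones and esters, here run in one flask. The 1,2-dioxane closes in the 6-exo-trig mode by O1–C7a bond formation, so the two C=C bonds and O2 are stitched into the ring in a formal hydrogenative (2+2+2) sense. C7a is controlled by the existing C4a centre, because the tether C4–C3–O2 can deliver O1 only to the butenolide face that carries C4, which enforces the cis ring fusion and gives (7aS) from (4aS). C3 is created when O2 meets a planar radical remote from C4a, so no substrate control is expected and both C3 epimers should form in comparable amounts; the (3R) isomer 17, with the C3 methyl cis to the C4a methyl, is separated by chromatography from its (3S) epimer, which is the acknowledged cost of this step. The step needs hydrogen-atom transfer to the 1,1-disubstituted alkene in preference to the butenolide C=C, which the electron-poor, 1,2-disubstituted nature of the latter should secure, and removal of cobalt before the hydroperoxide is freed, which protects the O–O bond.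

**Compound list**

1 | (R)-2-methylglycidol, [(2R)-2-methyloxiran-2-yl]methanol | C[C@@]1(CO)CO1 | starting material
2 | phenylmagnesium bromide | Br[Mg]c1ccccc1 | starting material
3 | 1,9-dibromononane | BrCCCCCCCCCBr | starting material
4 | (9-bromononyl)benzene | BrCCCCCCCCCc1ccccc1 | intermediate
5 | 2,3-dibromoprop-1-ene | C=C(Br)CBr | starting material
6 | (9-phenylnonyl)magnesium bromide | Br[Mg]CCCCCCCCCc1ccccc1 | intermediate
7 | 2-bromo-12-phenyldodec-1-ene | C=C(Br)CCCCCCCCCCc1ccccc1 | intermediate
8 | (12-phenyldodec-1-en-2-yl)magnesium bromide | C=C([Mg]Br)CCCCCCCCCCc1ccccc1 | intermediate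
9 | lithium [(2R)-2-methyloxiran-2-yl]methanolate | C[C@@]1(C[O-])CO1.[Li+] | intermediate
10 | (2S)-2-methyl-4-methylidene-14-phenyltetradecane-1,2-diol | C[C@@](O)(CO)CC(=C)CCCCCCCCCCc1ccccc1 | intermediate
11 | (2S)-2-hydroxy-2-methyl-4-methylidene-14-phenyltetradecanal | C[C@@](O)(C=O)CC(=C)CCCCCCCCCCc1ccccc1 | intermediate
12 | methyl 2-[bis(2,2,2-trifluoroethoxy)phosphoryl]acetate | COC(=O)CP(=O)(OCC(F)(F)F)OCC(F)(F)F | starting material
13 | methyl (2Z,4S)-4-hydroxy-4-methyl-6-methylidene-16-phenylhexadec-2-enoate | COC(=O)/C=C\[C@@](C)(O)CC(=C)CCCCCCCCCCc1ccccc1 | intermediate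
14 | (5S)-5-methyl-5-(2-methylidene-12-phenyldodecyl)furan-2(5H)-one | C=C(CCCCCCCCCCc1ccccc1)C[C@]2(C)OC(=O)C=C2 | intermediate
15 | (5S)-5-methyl-5-[(2R)-2-methyl-12-phenyl-2-(triethylsilylperoxy)dodecyl]furan-2(5H)-one (the epimer that leads to 17; its 2′-epimer forms alongside) | CC[Si](CC)(CC)OO[C@](C)(CCCCCCCCCCc1ccccc1)C[C@]2(C)OC(=O)C=C2 | intermediate
16 | (5S)-5-[(2R)-2-hydroperoxy-2-methyl-12-phenyldodecyl]-5-methylfuran-2(5H)-one (the epimer that leads to 17; its 2′-epimer forms alongside) | OO[C@](C)(CCCCCCCCCCc1ccccc1)C[C@]2(C)OC(=O)C=C2 | intermediate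
17 | (3R,4aS,7aS)-3,4a-dimethyl-3-(10-phenyldecyl)tetrahydro-3H-furo[3,2-c][1,2]dioxin-6(4H)-one | C[C@@]1(CCCCCCCCCCc2ccccc2)C[C@]2(C)OC(=O)C[C@@H]2OO1 | target

**Step count and risks**

Total steps: 6. Longest linear sequence: 6 (steps 1 to 6 from 2 and 3; 1 enters at step 3).

Steps most likely to fail:

Step 6 (key step). What may go wrong: hydrogen-atom transfer to the butenolide C=C in competition with the 1,1-disubstituted alkene; metal-induced homolysis of the O–O bond once the hydroperoxide is free; and, inherently, unselective O2 capture at C3 that sends a comparable share of the material to the C3 epimer. The fallback sets out from 14 and comes back at 16, and installs the tertiary peroxide by an ionic instead of a radical path. Markovnikov addition of HBr (HBr in AcOH, CH2Cl2, 0 °C) should give the tertiary bromide (5S)-5-(2-bromo-2-methyl-12-phenyldodecyl)-5-methylfuran-2(5H)-one F1. Silver-assisted perhydrolysis (AgOCOCF3, anhydrous H2O2 in Et2O, 0 °C) should replace bromide by OOH through the tertiary cation and give 16 with its epimer, which is cyclised with Et2NH in CF3CH2OH as in step 6. This takes cobalt and silane out of the sequence; the C3 epimers must still be separated.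

Step 5. What may go wrong: erosion of Z-selectivity, which leaves an E-enoate that cannot lactonise, and base-induced self-condensation of the α-hydroxy aldehyde. The fallback sets out from 11 and comes back at 14, and closes the lactone by metathesis instead of olefination. Wittig methylenation (Ph3P=CH2, THF, 0 °C) should give (3S)-3-methyl-5-methylidene-15-phenylpentadec-1-en-3-ol F2. Acylation with acryloyl chloride (Et3N, DMAP, CH2Cl2) should give (3S)-3-methyl-5-methylidene-15-phenylpentadec-1-en-3-yl prop-2-enoate F3. Ring-closing metathesis with the second-generation Grubbs catalyst (CH2Cl2, 40 °C) should join the acrylate and the vinyl group into the five-membered butenolide in preference to the hindered 1,1-disubstituted alkene, which returns the route to 14.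

Step 3. What may go wrong: slow or Wurtz-type magnesium insertion into the hindered alkenyl bromide, and opening of the epoxide by bromide instead of carbon. The fallback sets out from 1 and comes back at 15, and attaches the long chain late by cross-metathesis. 1 is opened with commercial isopropenylmagnesium bromide (2.2 equiv, CuI cat., THF, −30 → 0 °C) to give (2S)-2,4-dimethylpent-4-ene-1,2-diol F4. IBX oxidation should give (2S)-2-hydroxy-2,4-dimethylpent-4-enal F5. Olefination with 12 as in step 5 should give, through methyl (2Z,4S)-4-hydroxy-4,6-dimethylhepta-2,6-dienoate F6 (not isolated), the butenolide (5S)-5-methyl-5-(2-methylprop-2-en-1-yl)furan-2(5H)-one F7. 11-Phenylundec-1-ene F8 is made from 2 and 11-bromoundec-1-ene (Li2CuCl4 cat., THF). Cross-metathesis of F7 with excess F8 (second-generation Hoveyda–Grubbs catalyst, CH2Cl2, 40 °C) should give (5S)-5-methyl-5-(2-methyl-12-phenyldodec-2-en-1-yl)furan-2(5H)-one F9 as an E/Z mixture. Hydrogen-atom transfer to either alkene isomer generates the same tertiary radical as 14 does, so F9 is submitted to the first stage of step 6 and re-enters the route at 15.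

**Further compounds**

F1 | step 6 | (5S)-5-(2-bromo-2-methyl-12-phenyldodecyl)-5-methylfuran-2(5H)-one (both C2′ epimers) | CC(Br)(CCCCCCCCCCc1ccccc1)C[C@]2(C)OC(=O)C=C2
F2 | step 5 | (3S)-3-methyl-5-methylidene-15-phenylpentadec-1-en-3-ol | C[C@@](O)(C=C)CC(=C)CCCCCCCCCCc1ccccc1
F3 | step 5 | (3S)-3-methyl-5-methylidene-15-phenylpentadec-1-en-3-yl prop-2-enoate | C=CC(=O)O[C@](C)(C=C)CC(=C)CCCCCCCCCCc1ccccc1
F4 | step 3 | (2S)-2,4-dimethylpent-4-ene-1,2-diol | C[C@@](O)(CO)CC(C)=C
F5 | step 3 | (2S)-2-hydroxy-2,4-dimethylpent-4-enal | C[C@@](O)(C=O)CC(C)=C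
F6 | step 3 | methyl (2Z,4S)-4-hydroxy-4,6-dimethylhepta-2,6-dienoate | COC(=O)/C=C\[C@@](C)(O)CC(C)=C
F7 | step 3 | (5S)-5-methyl-5-(2-methylprop-2-en-1-yl)furan-2(5H)-one | CC(=C)C[C@]1(C)OC(=O)C=C1
F8 | step 3 | 11-phenylundec-1-ene | C=CCCCCCCCCCc1ccccc1
F9 | step 3 | (5S)-5-methyl-5-(2-methyl-12-phenyldodec-2-en-1-yl)furan-2(5H)-one (E/Z mixture) | CC(=CCCCCCCCCCc1ccccc1)C[C@]2(C)OC(=O)C=C2
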